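**Retrosynthetic overview**

- Target: a diaryl ether of ring B (numbered from its ether carbon C1: OH on C2, Br on C3, C4 and C6) and the anisole ring A (ether oxygen on C1', OMe on C2', Br on C3' and C5').
- Feature used: in ring A the bromines at C3' and C5' lie ortho and para to the C2' oxygen, and the other ortho position (C1') holds the ether oxygen. This is the pattern a free 2-aryloxyphenol takes up on bromination, so ring A is carried as a cyclohexenone ring and made aromatic late.
- Disconnections: O-methylation and O-debenzylation last; the two C–Br bonds and the aromatic sextet of ring A in one operation from a 2-aryloxycyclohex-2-enone; the enone C2–O bond by phenoxide opening of 2,3-epoxycyclohexanone and loss of water.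
- Ring B phenol: from 3-bromo-2-hydroxybenzaldehyde by O-benzylation, Baeyer–Villiger exchange of CHO for OH, and bromination ortho and para to that new OH (C6 and C4); the C3 bromine comes with the starting material.
- Ring order: ring B is aromatic from the start; the carbocycle of ring A comes from cyclohex-2-en-1-one and is aromatized in step 6; apart from the transient epoxide no ring is closed.

Key step: step 6

Remark: the target has no stereocentre. Epoxy ketone 8, adduct 9 and bromo enone 11 are racemic and their stereocentres are erased by step 6, so the SMILES of 8 and 9 show one enantiomer with the correct relative configuration and 11 is given without configuration.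

**Route**

Step 1
Reactants: 1 3-bromo-2-hydroxybenzaldehyde
Product: 2 2-(benzyloxy)-3-bromobenzaldehyde
Conditions: BnBr (1.2 equiv), K2CO3 (1.5 equiv), DMF, rt
Reagents that add atoms: benzyl bromide, BrCc1ccccc1
Why: Williamson ether synthesis, in which the acidic phenoxide displaces bromide from the benzylic carbon by SN2 and no other nucleophilic site is present.

Step 2
Reactants: 2 2-(benzyloxy)-3-bromobenzaldehyde
Product: 4 2-(benzyloxy)-3-bromophenol, via aryl formate 3 (not isolated)
Conditions: mCPBA (1.3 equiv), CH2Cl2, 0 °C to rt; aq. NaHCO3 wash; then K2CO3 (0.2 equiv), MeOH, rt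
Reagents that add atoms: mCPBA (3-chloroperoxybenzoic acid), OOC(=O)c1cccc(Cl)c1
Why: Baeyer–Villiger (Dakin-type) oxidation, in which the ortho-alkoxyaryl group should migrate in preference to hydride to give the formate, whose methanolysis frees the phenol.

Step 3
Reactants: 4 2-(benzyloxy)-3-bromophenol
Product: 6 2-(benzyloxy)-3,4,6-tribromophenol, via dibromophenol 5 (not isolated)
Conditions: NBS (2.05 equiv), MeCN, 0 °C to rt
Reagents that add atoms: N-bromosuccinimide, O=C1CCC(=O)N1Br
Why: electrophilic aromatic bromination directed by the free OH to its para (C4) and open ortho (C6) positions, while C5 is meta to OH and only para to a benzyloxy group twisted out of conjugation by its two ortho neighbours, and the acid-free reagent spares the benzyl ether.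

Step 4
Reactants: 7 cyclohex-2-en-1-one
Product: 8 racemic 2,3-epoxycyclohexan-1-one
Conditions: H2O2 (30% aq., 1.5 equiv), NaOH (0.1 equiv), MeOH, 0 °C
Reagents that add atoms: hydrogen peroxide, OO
Why: Weitz–Scheffer nucleophilic epoxidation (conjugate addition of hydroperoxide, then closure of the enolate onto the O–O bond), which forms the two stereocentres as a racemate with the cis fusion that the three-membered ring enforces.

Step 5
Reactants: 6 2-(benzyloxy)-3,4,6-tribromophenol (1.0 equiv); 8 racemic 2,3-epoxycyclohexan-1-one (1.5 equiv)
Product: 10 2-[2-(benzyloxy)-3,4,6-tribromophenoxy]cyclohex-2-en-1-one, via trans hydroxy ketone 9 (not isolated)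
Conditions: Cs2CO3 (0.5 equiv), DMF, 80 °C
Reagents that add atoms: none
Why: the known conversion of α,β-epoxy ketones into 2-alkoxy- and 2-aryloxy-enones, in which the phenoxide opens the epoxide by SN2 at the carbonyl-activated C2 with inversion (trans adduct 9) and base-mediated E1cB loss of water across C2–C3 then removes both stereocentres.

Step 6
Reactants: 10 2-[2-(benzyloxy)-3,4,6-tribromophenoxy]cyclohex-2-en-1-one
Product: 15 2-[2-(benzyloxy)-3,4,6-tribromophenoxy]-4,6-dibromophenol, via bromo enone 11 (not isolated), via dienone 12 (not isolated), via aryloxyphenol 13 (not isolated), via monobromophenol 14 (not isolated)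
Conditions: CuBr2 (6.5 equiv), LiBr (2 equiv), MeCN, reflux
Reagents that add atoms: CuBr2, Br[Cu]Br
Why: CuBr2 should brominate the enone at C6 through its cross-conjugated enol (copper enolate), bromo enone 11 should lose HBr across C5–C6 with bromide assistance to give the 2,5-dienone 12, and this tautomerizes to 2-aryloxyphenol 13, which the remaining CuBr2 brominates para to the new OH (14) and then ortho to it. The closest known reaction type is the CuBr2/LiBr aromatization of cyclohex-2-enones to phenols, in which excess reagent is known to carry the phenol on to ring-brominated products. No ring is closed and no stereocentre is made, since the six-membered carbocycle that becomes ring A is only dehydrogenated and substituted. The step needs bromine to enter at C6 and not at C3 of the enol-ether double bond, which is secured because C2=C3 is part of the enone and carries only a poorly donating, tribrominated aryloxy group, whereas the α'-enol is the reactive nucleophile. It also needs ring bromination in the new ring only and at the right carbons, and there the free OH outranks every other director, with its para and one ortho position open and its second ortho position occupied by the ether oxygen, while the single free carbon of ring B (C5) is meta to the ether oxygen, para to a twisted benzyloxy group and flanked by two bromines. The benzyl ether has to survive the HBr set free, which the low basicity of an oxygen on a tribrominated ring should allow.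

Step 7
Reactants: 15 2-[2-(benzyloxy)-3,4,6-tribromophenoxy]-4,6-dibromophenol
Product: 16 1-[2-(benzyloxy)-3,4,6-tribromophenoxy]-3,5-dibromo-2-methoxybenzene
Conditions: MeI (3 equiv), K2CO3 (2 equiv), DMF, rt to 40 °C
Reagents that add atoms: iodomethane, CI
Why: Williamson O-methylation of the only free, acidic phenol with a small SN2 electrophile that tolerates the flanking bromine and aryloxy groups.

Step 8
Reactants: 16 1-[2-(benzyloxy)-3,4,6-tribromophenoxy]-3,5-dibromo-2-methoxybenzene
Product: 18 2,3,5-tribromo-6-(3,5-dibromo-2-methoxyphenoxy)phenol, via aryloxydichloroborane 17 (not isolated)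
Conditions: BCl3 (3 equiv), pentamethylbenzene (3 equiv), CH2Cl2, −78 °C; then H2O
Reagents that add atoms: none
Why: Lewis-acid debenzylation, in which BCl3 activates the benzyl ether oxygen and the benzyl cation is trapped by pentamethylbenzene (Friedel–Crafts scavenging), conditions under which aryl methyl ethers, diaryl ethers and aryl bromides are expected to persist before hydrolysis of the B–O bond frees the phenol.

**Compound list**

1 | 3-bromo-2-hydroxybenzaldehyde | O=Cc1cccc(Br)c1O | starting material
2 | 2-(benzyloxy)-3-bromobenzaldehyde | O=Cc1cccc(Br)c1OCc1ccccc1 | intermediate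
3 | 2-(benzyloxy)-3-bromophenyl formate | O=COc1cccc(Br)c1OCc1ccccc1 | intermediate
4 | 2-(benzyloxy)-3-bromophenol | Oc1cccc(Br)c1OCc1ccccc1 | intermediate
5 | 2-(benzyloxy)-3,4-dibromophenol | Oc1ccc(Br)c(Br)c1OCc1ccccc1 | intermediate
6 | 2-(benzyloxy)-3,4,6-tribromophenol | Oc1c(Br)cc(Br)c(Br)c1OCc1ccccc1 | intermediate
7 | cyclohex-2-en-1-one | O=C1C=CCCC1 | starting material
8 | racemic 2,3-epoxycyclohexan-1-one (7-oxabicyclo[4.1.0]heptan-2-one, cis-fused, one enantiomer drawn) | O=C1CCC[C@@H]2O[C@H]12 | intermediate
9 | racemic trans-2-[2-(benzyloxy)-3,4,6-tribromophenoxy]-3-hydroxycyclohexan-1-one (one enantiomer drawn) | O=C1CCC[C@H](O)[C@H]1Oc1c(Br)cc(Br)c(Br)c1OCc1ccccc1 | intermediate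
10 | 2-[2-(benzyloxy)-3,4,6-tribromophenoxy]cyclohex-2-en-1-one | O=C1CCCC=C1Oc1c(Br)cc(Br)c(Br)c1OCc1ccccc1 | intermediate
11 | racemic 6-bromo-2-[2-(benzyloxy)-3,4,6-tribromophenoxy]cyclohex-2-en-1-one | O=C1C(Br)CCC=C1Oc1c(Br)cc(Br)c(Br)c1OCc1ccccc1 | intermediate
12 | 2-[2-(benzyloxy)-3,4,6-tribromophenoxy]cyclohexa-2,5-dien-1-one | O=C1C=CCC=C1Oc1c(Br)cc(Br)c(Br)c1OCc1ccccc1 | intermediate
13 | 2-[2-(benzyloxy)-3,4,6-tribromophenoxy]phenol | Oc1ccccc1Oc1c(Br)cc(Br)c(Br)c1OCc1ccccc1 | intermediate
14 | 2-[2-(benzyloxy)-3,4,6-tribromophenoxy]-4-bromophenol | Oc1ccc(Br)cc1Oc1c(Br)cc(Br)c(Br)c1OCc1ccccc1 | intermediate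
15 | 2-[2-(benzyloxy)-3,4,6-tribromophenoxy]-4,6-dibromophenol | Oc1c(Br)cc(Br)cc1Oc1c(Br)cc(Br)c(Br)c1OCc1ccccc1 | intermediate
16 | 1-[2-(benzyloxy)-3,4,6-tribromophenoxy]-3,5-dibromo-2-methoxybenzene | COc1c(Br)cc(Br)cc1Oc1c(Br)cc(Br)c(Br)c1OCc1ccccc1 | intermediate
17 | dichloro[2,3,5-tribromo-6-(3,5-dibromo-2-methoxyphenoxy)phenoxy]borane | COc1c(Br)cc(Br)cc1Oc1c(Br)cc(Br)c(Br)c1OB(Cl)Cl | intermediate
18 | 2,3,5-tribromo-6-(3,5-dibromo-2-methoxyphenoxy)phenol | COc1c(Br)cc(Br)cc1Oc1c(Br)cc(Br)c(Br)c1O | target

**Step count**

Total step count: 8. Longest linear sequence: 7 steps (steps 1, 2, 3, 5, 6, 7 and 8, from compound 1).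

**Steps most likely to fail**

Step 6. Three processes could spoil the one-pot aromatization and bromination: addition of bromine to the C2=C3 enol-ether double bond in competition with α'-bromination; entry of the second ring bromine para to the aryloxy oxygen in place of ortho to the OH; and acid cleavage of the benzyl ether by the HBr that accumulates at reflux. The fallback separates dehydrogenation from bromination and avoids acid. It sets out from 10. Soft enolization (TBSOTf, Et3N, CH2Cl2, 0 °C) should give the cross-conjugated silyl dienol ether tert-butyl({6-[2-(benzyloxy)-3,4,6-tribromophenoxy]cyclohexa-1,5-dien-1-yl}oxy)dimethylsilane F1. DDQ (CH2Cl2, rt) should dehydrogenate this cyclohexa-1,3-diene by hydride abstraction to the aryl silyl ether tert-butyl{2-[2-(benzyloxy)-3,4,6-tribromophenoxy]phenoxy}dimethylsilane F2. TBAF in THF then frees phenol 13, this time isolated, and NBS (2.05 equiv) in MeCN at 0 °C brominates it para and ortho to the OH. The route is rejoined at 15.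

Step 5. The 2,6-disubstituted, weakly nucleophilic phenoxide may open the epoxide too slowly, so that base-induced isomerization and self-condensation of the epoxy ketone consume it first, or the dehydration may stall at the aldol-type adduct. The fallback replaces the epoxide opening by an SN2 reaction on an α-halo ketone. It sets out from 6, which is alkylated with 2-chlorocyclohexanone (K2CO3, NaI (cat.), DMF, 60 °C) to give racemic 2-[2-(benzyloxy)-3,4,6-tribromophenoxy]cyclohexan-1-one F3. Iodine-catalysed dehydrogenative aromatization (I2 (0.2 equiv), DMSO, 100 °C; repeated α-iodination and HI loss with DMSO as terminal oxidant) should convert F3 into phenol 13, and NBS (2.05 equiv) in MeCN then gives the dibromophenol. The route is rejoined at 15; enone 10 is bypassed.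

Step 8. Coordination of BCl3 to the electron-poor, flanked benzyl ether oxygen may be slow, and the higher temperature then needed could start cleavage of the hindered methyl ether next to the diaryl ether oxygen. The fallback removes the benzyl group by a radical pathway instead of a Lewis acid. It sets out from 16. Benzylic bromination (NBS (1.05 equiv), AIBN (cat.), PhCF3, 80 °C) should give racemic 1-{2-[bromo(phenyl)methoxy]-3,4,6-tribromophenoxy}-3,5-dibromo-2-methoxybenzene F4, and hydrolysis of this α-bromo ether (aq. NaHCO3, acetone, rt) releases benzaldehyde and the phenol. The route is rejoined at 18.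

**Further compounds**

F1 | step 6 | tert-butyl({6-[2-(benzyloxy)-3,4,6-tribromophenoxy]cyclohexa-1,5-dien-1-yl}oxy)dimethylsilane | CC(C)(C)[Si](C)(C)OC1=CCCC=C1Oc1c(Br)cc(Br)c(Br)c1OCc1ccccc1
F2 | step 6 | tert-butyl{2-[2-(benzyloxy)-3,4,6-tribromophenoxy]phenoxy}dimethylsilane | CC(C)(C)[Si](C)(C)Oc1ccccc1Oc1c(Br)cc(Br)c(Br)c1OCc1ccccc1
F3 | step 5 | racemic 2-[2-(benzyloxy)-3,4,6-tribromophenoxy]cyclohexan-1-one | O=C1CCCCC1Oc1c(Br)cc(Br)c(Br)c1OCc1ccccc1
F4 | step 8 | racemic 1-{2-[bromo(phenyl)methoxy]-3,4,6-tribromophenoxy}-3,5-dibromo-2-methoxybenzene | COc1c(Br)cc(Br)cc1Oc1c(Br)cc(Br)c(Br)c1OC(Br)c1ccccc1
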